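Does the yield of E after 5.0 min follow temperature, or do the three flasks come out alike?

| flask | J | G | temperature | remark | time |
|---|---|---|---|---|---|
| red | 0.016 M | 1.1 mM (held) | −30 °C | run made earlier |  |
| ochre | 0.036 M | 1.1 mM (held) | 5 °C | run made earlier |  |
| autumn | 0.024 M | 1.1 mM (held) | 5 °C |  | 5.0 min |
| dawn | 0.024 M | 1.1 mM (held) | 35 °C |  | 5.0 min |
| spring | 0.024 M | 1.1 mM (held) | −25 °C |  | 5.0 min |

| red: time / min | red: E / % | ochre: time / min | ochre: E / % |
|---|---|---|---|
| 1.33 | 0 | 0.833 | 4 |
| 3.00 | 8 | 1.50 | 3 |
| 8.00 | 21 | 2.50 | 10 |
| 15.0 | 37 | 3.00 | 6 |

(standard deviation of a reading: 2 percentage points)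

- which flask leads in amount of E, in percent of the J charged ("all alike" within 1.5 percentage points) (autumn / dawn / spring / all alike)
- how much E is there at the end, in percent of the J charged: autumn
- how much E is there at the end, in percent of the J charged: dawn
- how much E is there at the end, in percent of the J charged: spring

Turn the question round: for the flasks to tie, the share of charged J converted per minute must come out the same at −25 °C, 5 °C and 35 °C. Carried over 5.0 min, the pace of the red run gives 12.3% and that of the ochre run 14.5%, a gap about the size of the scatter, so a tie looks possible. That reading of the two runs asks for a step proportional to [J] that is flat in temperature from −30 °C to 5 °C.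

You have a second reading if you count in concentration. The last readings of the ochre run give 1.05 mM/min of E. If each E takes up one G, that rate would consume a saturated 1.1 mM in 1.05 min, less than the time of the last ochre reading, so G must keep dissolving. Call this rate the feed ceiling, my estimate, with the scatter of the readings, of the most G a flask takes up per minute; it assumes dissolution is the rate-limiting step in the ochre run, which the readings cannot prove. For 0.024 M of J this estimate puts the cap on E near 21.8%. The red run, at 0.395 mM/min, lies below the ceiling, so I carry its percentage pace to the cold spring flask, about 12.3%. My reckoning puts autumn and dawn level near the cap and spring behind, a gap wider than the margin.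

The forecast reads the runs as “first order in J with almost no temperature dependence” and gives all alike, with autumn 14%, dawn 15% and spring 13%.

The flasks give autumn 18.2%, dawn 10.4% and spring 13.2%, so autumn leads.

    J + X ⇌ E (K = 1430 /M, k = 625 /M/min, Ea = 39.0 kJ/mol, ΔH = −40.0 kJ/mol)
    J + 2 X → L (k = 11500 /M²/min, Ea = 35.0 kJ/mol)
    G ⇌ X, rate k3*(csat - [X]) (kL = 0.967 /min)
    (constants at 5 °C)

The three stay under the ceiling of 21.8%, but dawn, which I put near it, falls well short. In dawn at 2.16 min, the forward rate of J + X to E, taken alone, corresponds to a half-life of J of 0.79 min, shorter than the run, yet at the end dawn holds 87.5% of J beside 10.4% of E, and this step runs both ways.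

In a flask like dawn with 0.060 M of J, the ceiling caps E at 8.75%; the computed flask holds 6.13%.

(The readings stem from a simulated flask with constants of no real substance; scatter was added.)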